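**Retrosynthetic overview**

1. Sauriol B 21 ⇐ thiolane carbinol 20. The methyl carbons C9 and C9' on the adjacent stereocentres C8 and C8' are carried as the two CH2–S arms of a trans-3,4-disubstituted thiolane (ring S–C9–C8–C8'–C9'), which Raney Ni opens at the end.
2. 20 ⇐ thiolane aldehyde 16 + aryllithium 19 (C7'–ring B bond); 16 ⇐ keto imide 13 by reduction, benzylic deoxygenation at C7 and oxidation at C7'.
3. 13 ⇐ E-aroylacryloyl imide 10 + thioformaldehyde S-methylide 12 (from 11): a [3+2] cycloaddition that forms C8–C9 and C8'–C9', closes the thiolane and sets C8 and C8'.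
4. 10 ⇐ ring A acetophenone 4 + glyoxylic acid 5 + 4-benzyl-2-oxazolidinone 8; 4 ⇐ aldehyde 1.
5. Ring order: rings A and B are bought; the thiolane is the only ring formed (step 6) and it is cleaved again in step 12.

Key step: step 6

Numbering: lignan numbering is used (C7/C7' benzylic carbons, C8/C8' stereocentres, C9/C9' methyl carbons; ring A = 3,4-dihydroxy-5-methoxyphenyl on C7, ring B = 4-hydroxy-3,5-dimethoxyphenyl on C7'); the target is (8R,8'R).

Assumption: the uncatalysed ylide addition is taken to be only moderately face-selective; the route requires only that the two trans adducts, which are diastereomers because of the auxiliary, can be separated.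

**Route**

Step 1
Reactants: 1 3,4-dihydroxy-5-methoxybenzaldehyde
Product: 2 3,4-bis(benzyloxy)-5-methoxybenzaldehyde
Conditions: BnBr, K2CO3, DMF, 60 °C
Reagents that add atoms: benzyl bromide, BrCc1ccccc1
Why: Williamson etherification of both phenols with a reactive benzylic halide and carbonate base, the aldehyde being inert under these conditions.

Step 2
Reactants: 2 3,4-bis(benzyloxy)-5-methoxybenzaldehyde
Product: 3 1-[3,4-bis(benzyloxy)-5-methoxyphenyl]ethanol (racemic)
Conditions: MeMgBr, THF, 0 °C; aq NH4Cl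
Reagents that add atoms: methylmagnesium bromide, C[Mg]Br
Why: Grignard addition to a non-enolisable aryl aldehyde gives the secondary benzylic alcohol, whose uncontrolled stereocentre is removed in step 3.

Step 3
Reactants: 3 1-[3,4-bis(benzyloxy)-5-methoxyphenyl]ethanol (racemic)
Product: 4 1-[3,4-bis(benzyloxy)-5-methoxyphenyl]ethanone
Conditions: Dess–Martin periodinane, CH2Cl2, rt
Reagents that add atoms: none
Why: Dess–Martin oxidation of a secondary benzylic alcohol to the aryl methyl ketone, with benzyl ethers unaffected.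

Step 4
Reactants: 4 1-[3,4-bis(benzyloxy)-5-methoxyphenyl]ethanone; 5 glyoxylic acid (as monohydrate)
Product: 7 (E)-4-[3,4-bis(benzyloxy)-5-methoxyphenyl]-4-oxobut-2-enoic acid, via β-hydroxy acid 6 (not isolated)
Conditions: AcOH, reflux
Reagents that add atoms: none
Why: Acid-mediated aldol condensation of the enolised methyl ketone with the aldehyde of glyoxylic acid, followed by thermal dehydration of 6, should give the conjugated acid as its more stable E isomer, aryl benzyl ethers tolerating hot acetic acid.

Step 5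
Reactants: 7 (E)-4-[3,4-bis(benzyloxy)-5-methoxyphenyl]-4-oxobut-2-enoic acid; 8 4-benzyl-2-oxazolidinone (the enantiomer that gives the 3S,4S thiolane in step 6)
Product: 10 4-benzyl-3-[(E)-4-(3,4-bis(benzyloxy)-5-methoxyphenyl)-4-oxobut-2-enoyl]oxazolidin-2-one, via mixed pivalic anhydride 9 (not isolated)
Conditions: PivCl, Et3N, THF, −20 °C; then 8, LiCl, −20 °C → rt
Reagents that add atoms: pivaloyl chloride, CC(C)(C)C(=O)Cl (pivaloyl group held only in intermediate 9)
Why: N-acylation of the oxazolidinone through the mixed pivalic anhydride under LiCl/Et3N activation avoids strong base near the electrophilic ene-dione, the nucleophile attacks the unhindered enoyl carbonyl and the E geometry is retained.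

Step 6
Reactants: 10 4-benzyl-3-[(E)-4-(3,4-bis(benzyloxy)-5-methoxyphenyl)-4-oxobut-2-enoyl]oxazolidin-2-one; 11 chloromethyl (trimethylsilyl)methyl sulfide
Product: 13 4-benzyl-3-{[(3S,4S)-4-(3,4-bis(benzyloxy)-5-methoxybenzoyl)thiolan-3-yl]carbonyl}oxazolidin-2-one, via thioformaldehyde S-methylide 12 (not isolated)
Conditions: 11 (2–3 equiv, slow addition), CsF, MeCN, rt
Reagents that add atoms: none
Why: Fluoride attacks silicon of 11 and chloride is expelled in a 1,3-elimination, giving the ylide 12, whose two carbon termini bond to the alkene carbons of 10 in one concerted suprafacial [3+2] cycloaddition (C8–C9 and C8'–C9'). The closest known reaction type is the 1,3-dipolar cycloaddition of this parent thiocarbonyl ylide to N-enoyl amides and imides bearing chiral auxiliaries, which yields trans-3,4-disubstituted thiolanes. The thiolane closes by intermolecular [3+2] annulation, the C–S–C unit of 12 bridging C8 and C8'. C8 and C8' are created together: their trans (like) relationship is copied from the E alkene because both bonds form on one face, and their absolute configuration follows from attack on the Si face of the imide-bound alkene carbon, which the auxiliary enantiomer is chosen to favour; the ylide adds to the face turned away from the benzyl group when the imide reacts as the rotamer with syn carbonyls and an s-cis enoyl unit, the only rotamer that holds the alkene beside C4 of the auxiliary. The step needs chemoselectivity for the C=C bond over the ketone and imide carbonyls, secured by the low LUMO of an alkene flanked by two acyl groups, and facial selectivity, which the auxiliary secures only in part, so the minor trans diastereomer is to be removed by chromatography or crystallisation and the configuration of 13 confirmed by X-ray analysis before it is carried on.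

Step 7
Reactants: 13 4-benzyl-3-{[(3S,4S)-4-(3,4-bis(benzyloxy)-5-methoxybenzoyl)thiolan-3-yl]carbonyl}oxazolidin-2-one
Product: 14 [3,4-bis(benzyloxy)-5-methoxyphenyl][(3S,4S)-4-(hydroxymethyl)thiolan-3-yl]methanol (both carbinol epimers)
Conditions: LiBH4, MeOH (1 equiv), THF, 0 °C → rt
Reagents that add atoms: none
Why: Borohydride reduction of the aryl ketone and reductive cleavage of the imide at its exocyclic carbonyl should give the diol and release auxiliary 8 for recovery; the new carbinol centre is uncontrolled and is removed in step 8, while C8 and C8' lose their enolisable neighbours without epimerisation.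

Step 8
Reactants: 14 [3,4-bis(benzyloxy)-5-methoxyphenyl][(3S,4S)-4-(hydroxymethyl)thiolan-3-yl]methanol (both carbinol epimers)
Product: 15 {(3S,4R)-4-[3,4-bis(benzyloxy)-5-methoxybenzyl]thiolan-3-yl}methanol
Conditions: Et3SiH, BF3·OEt2, CH2Cl2, −40 → 0 °C
Reagents that add atoms: none
Why: Ionic hydrogenation, in which BF3 ionises only the para-alkoxy-stabilised benzylic alcohol and Et3SiH delivers hydride to the cation; the primary alcohol cannot ionise, any cyclic benzylic ether formed by its capture of the cation re-ionises to the same product, and low temperature with excess silane disfavours proton loss at C8.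

Step 9
Reactants: 15 {(3S,4R)-4-[3,4-bis(benzyloxy)-5-methoxybenzyl]thiolan-3-yl}methanol
Product: 16 (3S,4R)-4-[3,4-bis(benzyloxy)-5-methoxybenzyl]thiolane-3-carbaldehyde
Conditions: Dess–Martin periodinane, CH2Cl2, 0 °C → rt
Reagents that add atoms: none
Why: Dess–Martin oxidation of the primary alcohol to the aldehyde under non-basic conditions that leave the dialkyl sulfide and the α-stereocentre C8' untouched.

Step 10
Reactants: 17 4-bromo-2,6-dimethoxyphenol
Product: 18 2-(benzyloxy)-5-bromo-1,3-dimethoxybenzene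
Conditions: BnBr, K2CO3, DMF, 60 °C
Reagents that add atoms: benzyl bromide, BrCc1ccccc1
Why: Williamson etherification of the hindered phenol, which masks the acidic OH before metalation.

Step 11
Reactants: 16 (3S,4R)-4-[3,4-bis(benzyloxy)-5-methoxybenzyl]thiolane-3-carbaldehyde; 18 2-(benzyloxy)-5-bromo-1,3-dimethoxybenzene
Product: 20 [4-(benzyloxy)-3,5-dimethoxyphenyl]{(3S,4R)-4-[3,4-bis(benzyloxy)-5-methoxybenzyl]thiolan-3-yl}methanol (both carbinol epimers), via aryllithium 19 (not isolated)
Conditions: 18, n-BuLi, THF, −78 °C; then 16, −78 °C; H2O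
Reagents that add atoms: n-butyllithium, [Li]CCCC (lithium held only in intermediate 19)
Why: Bromine–lithium exchange followed by 1,2-addition of the aryllithium to the aldehyde forms the C7'–ring B bond; addition at −78 °C outruns enolisation so C8' is kept, and the uncontrolled carbinol centre is removed in step 12.

Step 12
Reactants: 20 [4-(benzyloxy)-3,5-dimethoxyphenyl]{(3S,4R)-4-[3,4-bis(benzyloxy)-5-methoxybenzyl]thiolan-3-yl}methanol (both carbinol epimers)
Product: 21 Sauriol B, 5-[(2R,3R)-4-(4-hydroxy-3,5-dimethoxyphenyl)-2,3-dimethylbutyl]-3-methoxybenzene-1,2-diol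
Conditions: Raney Ni (W-2, large excess, washed neutral), EtOH, reflux
Reagents that add atoms: none
Why: Raney Ni reductive desulfurisation cleaves both C–S bonds so that C9 and C9' become methyl groups, and the same hydrogen-loaded nickel hydrogenolyses the electron-rich benzylic C–OH bond and the three O-benzyl ethers, none of these cleavages touching a bond at C8 or C8'.

**Compound list**

1 | 3,4-dihydroxy-5-methoxybenzaldehyde | COc1cc(C=O)cc(O)c1O | starting material
2 | 3,4-bis(benzyloxy)-5-methoxybenzaldehyde | COc1cc(C=O)cc(OCc2ccccc2)c1OCc1ccccc1 | intermediate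
3 | 1-[3,4-bis(benzyloxy)-5-methoxyphenyl]ethanol (racemic) | COc1cc(C(C)O)cc(OCc2ccccc2)c1OCc1ccccc1 | intermediate
4 | 1-[3,4-bis(benzyloxy)-5-methoxyphenyl]ethanone | COc1cc(C(C)=O)cc(OCc2ccccc2)c1OCc1ccccc1 | intermediate
5 | glyoxylic acid (used as monohydrate) | O=CC(=O)O | starting material
6 | 4-[3,4-bis(benzyloxy)-5-methoxyphenyl]-2-hydroxy-4-oxobutanoic acid (racemic; not isolated) | COc1cc(C(=O)CC(O)C(=O)O)cc(OCc2ccccc2)c1OCc1ccccc1 | intermediate
7 | (E)-4-[3,4-bis(benzyloxy)-5-methoxyphenyl]-4-oxobut-2-enoic acid | COc1cc(C(=O)/C=C/C(=O)O)cc(OCc2ccccc2)c1OCc1ccccc1 | intermediate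
8 | 4-benzyl-2-oxazolidinone (one enantiomer; configuration of the auxiliary not encoded in the SMILES of 8, 10, 13 and F7) | O=C1NC(Cc2ccccc2)CO1 | starting material
9 | (E)-4-[3,4-bis(benzyloxy)-5-methoxyphenyl]-4-oxobut-2-enoic pivalic anhydride (not isolated) | COc1cc(C(=O)/C=C/C(=O)OC(=O)C(C)(C)C)cc(OCc2ccccc2)c1OCc1ccccc1 | intermediate
10 | 4-benzyl-3-[(E)-4-(3,4-bis(benzyloxy)-5-methoxyphenyl)-4-oxobut-2-enoyl]oxazolidin-2-one | COc1cc(C(=O)/C=C/C(=O)N2C(Cc3ccccc3)COC2=O)cc(OCc2ccccc2)c1OCc1ccccc1 | intermediate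
11 | chloromethyl (trimethylsilyl)methyl sulfide | C[Si](C)(C)CSCCl | starting material
12 | thioformaldehyde S-methylide (not isolated) | [CH2-][S+]=C | intermediate
13 | 4-benzyl-3-{[(3S,4S)-4-(3,4-bis(benzyloxy)-5-methoxybenzoyl)thiolan-3-yl]carbonyl}oxazolidin-2-one | COc1cc(C(=O)[C@H]2CSC[C@@H]2C(=O)N2C(Cc3ccccc3)COC2=O)cc(OCc2ccccc2)c1OCc1ccccc1 | intermediate
14 | [3,4-bis(benzyloxy)-5-methoxyphenyl][(3S,4S)-4-(hydroxymethyl)thiolan-3-yl]methanol (both carbinol epimers) | COc1cc(C(O)[C@H]2CSC[C@@H]2CO)cc(OCc2ccccc2)c1OCc1ccccc1 | intermediate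
15 | {(3S,4R)-4-[3,4-bis(benzyloxy)-5-methoxybenzyl]thiolan-3-yl}methanol | COc1cc(C[C@H]2CSC[C@@H]2CO)cc(OCc2ccccc2)c1OCc1ccccc1 | intermediate
16 | (3S,4R)-4-[3,4-bis(benzyloxy)-5-methoxybenzyl]thiolane-3-carbaldehyde | COc1cc(C[C@H]2CSC[C@@H]2C=O)cc(OCc2ccccc2)c1OCc1ccccc1 | intermediate
17 | 4-bromo-2,6-dimethoxyphenol | COc1cc(Br)cc(OC)c1O | starting material
18 | 2-(benzyloxy)-5-bromo-1,3-dimethoxybenzene | COc1cc(Br)cc(OC)c1OCc1ccccc1 | intermediate
19 | [4-(benzyloxy)-3,5-dimethoxyphenyl]lithium (not isolated) | [Li]c1cc(OC)c(OCc2ccccc2)c(OC)c1 | intermediate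
20 | [4-(benzyloxy)-3,5-dimethoxyphenyl]{(3S,4R)-4-[3,4-bis(benzyloxy)-5-methoxybenzyl]thiolan-3-yl}methanol (both carbinol epimers) | COc1cc(C[C@H]2CSC[C@@H]2C(O)c2cc(OC)c(OCc3ccccc3)c(OC)c2)cc(OCc2ccccc2)c1OCc1ccccc1 | intermediate
21 | Sauriol B, 5-[(2R,3R)-4-(4-hydroxy-3,5-dimethoxyphenyl)-2,3-dimethylbutyl]-3-methoxybenzene-1,2-diol | COc1cc(C[C@@H](C)[C@H](C)Cc2cc(OC)c(O)c(OC)c2)cc(O)c1O | target

**Step count**

Total steps: 12. Longest linear sequence: 11 steps (steps 1–9, 11 and 12); step 10 is the one-step side branch for ring B.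

**Steps most likely to fail, with fallbacks**

Step 6. The ylide may add with poor facial selectivity, because the imide rotamer with anti carbonyls, in which the benzyl group is remote from the alkene, also reacts, and fluoride may erode the imide during the slow addition. The fallback separates ring formation from the auxiliary and replaces induction by resolution; it sets out from acid 7 and comes back at 14. Acid 7 is methylated (MeI, K2CO3, DMF) to methyl (E)-4-[3,4-bis(benzyloxy)-5-methoxyphenyl]-4-oxobut-2-enoate F1. The same ylide (11, CsF, MeCN) adds to this plain aroylacrylate, which asks for no facial control and has no auxiliary to lose, giving racemic methyl trans-4-[3,4-bis(benzyloxy)-5-methoxybenzoyl]thiolane-3-carboxylate F2. LiOH in THF/H2O gives racemic trans-4-[3,4-bis(benzyloxy)-5-methoxybenzoyl]thiolane-3-carboxylic acid F3; trans is the stable arrangement, so the basic step should not scramble it. PivCl/Et3N converts it into the mixed pivalic anhydride F4, which acylates (S)-4-benzyl-2-oxazolidinone F8 (LiCl) to give (S)-4-benzyl-3-{[(3S,4S)-4-(3,4-bis(benzyloxy)-5-methoxybenzoyl)thiolan-3-yl]carbonyl}oxazolidin-2-one F9 together with (S)-4-benzyl-3-{[(3R,4R)-4-(3,4-bis(benzyloxy)-5-methoxybenzoyl)thiolan-3-yl]carbonyl}oxazolidin-2-one F5. The two diastereomers are separated by chromatography or crystallisation and F9 continues at step 7 to give 14.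

Step 12. Hydrogenolysis of the benzylic C–OH bond may stall, or the carbinol may be dehydrogenated reversibly on nickel to the aryl ketone, which would allow epimerisation at C8'; prolonged heating to force the reaction risks ring hydrogenation. The fallback removes the oxygen by a cationic path before sulfur is touched; it sets out from 20 and comes back at 21. Ionic hydrogenation of 20 (Et3SiH, BF3·OEt2, CH2Cl2, −40 → 0 °C) gives (3R,4R)-3-[4-(benzyloxy)-3,5-dimethoxybenzyl]-4-[3,4-bis(benzyloxy)-5-methoxybenzyl]thiolane F6. Raney Ni in refluxing EtOH then has only to cleave the two C–S bonds and the three benzyl ethers to give 21.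

Step 8. The benzylic cation may be captured by the neighbouring primary hydroxyl to give a cyclic ether that re-opens slowly, proton loss and reprotonation may erode C8, and benzyl ethers may be lost on long exposure to the Lewis acid. The fallback changes the order of events so that the benzylic oxygen is removed before any hydroxyl group exists; it sets out from 13 and comes back at 15. Direct ionic hydrogenation of the aryl ketone of 13 (Et3SiH, CF3CO2H, CH2Cl2, 0 °C → rt) gives 4-benzyl-3-{[(3S,4R)-4-(3,4-bis(benzyloxy)-5-methoxybenzyl)thiolan-3-yl]carbonyl}oxazolidin-2-one F7. LiBH4 (MeOH, THF, 0 °C) then cleaves the imide reductively to 15 and returns auxiliary 8.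

**Further compounds**

F1 | step 6 | methyl (E)-4-[3,4-bis(benzyloxy)-5-methoxyphenyl]-4-oxobut-2-enoate | COC(=O)/C=C/C(=O)c1cc(OC)c(OCc2ccccc2)c(OCc2ccccc2)c1
F2 | step 6 | methyl trans-4-[3,4-bis(benzyloxy)-5-methoxybenzoyl]thiolane-3-carboxylate (racemic; 3S,4S enantiomer drawn) | COc1cc(C(=O)[C@H]2CSC[C@@H]2C(=O)OC)cc(OCc2ccccc2)c1OCc1ccccc1
F3 | step 6 | trans-4-[3,4-bis(benzyloxy)-5-methoxybenzoyl]thiolane-3-carboxylic acid (racemic; 3S,4S enantiomer drawn) | COc1cc(C(=O)[C@H]2CSC[C@@H]2C(=O)O)cc(OCc2ccccc2)c1OCc1ccccc1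
F4 | step 6 | trans-4-[3,4-bis(benzyloxy)-5-methoxybenzoyl]thiolane-3-carboxylic pivalic anhydride (racemic; 3S,4S enantiomer drawn; not isolated) | COc1cc(C(=O)[C@H]2CSC[C@@H]2C(=O)OC(=O)C(C)(C)C)cc(OCc2ccccc2)c1OCc1ccccc1
F5 | step 6 | (S)-4-benzyl-3-{[(3R,4R)-4-(3,4-bis(benzyloxy)-5-methoxybenzoyl)thiolan-3-yl]carbonyl}oxazolidin-2-one | COc1cc(C(=O)[C@@H]2CSC[C@H]2C(=O)N2[C@@H](Cc3ccccc3)COC2=O)cc(OCc2ccccc2)c1OCc1ccccc1
F6 | step 12 | (3R,4R)-3-[4-(benzyloxy)-3,5-dimethoxybenzyl]-4-[3,4-bis(benzyloxy)-5-methoxybenzyl]thiolane | COc1cc(C[C@H]2CSC[C@@H]2Cc2cc(OC)c(OCc3ccccc3)c(OC)c2)cc(OCc2ccccc2)c1OCc1ccccc1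
F7 | step 8 | 4-benzyl-3-{[(3S,4R)-4-(3,4-bis(benzyloxy)-5-methoxybenzyl)thiolan-3-yl]carbonyl}oxazolidin-2-one | COc1cc(C[C@H]2CSC[C@@H]2C(=O)N2C(Cc3ccccc3)COC2=O)cc(OCc2ccccc2)c1OCc1ccccc1
F8 | step 6 | (S)-4-benzyl-2-oxazolidinone | O=C1N[C@@H](Cc2ccccc2)CO1
F9 | step 6 | (S)-4-benzyl-3-{[(3S,4S)-4-(3,4-bis(benzyloxy)-5-methoxybenzoyl)thiolan-3-yl]carbonyl}oxazolidin-2-one | COc1cc(C(=O)[C@H]2CSC[C@@H]2C(=O)N2[C@@H](Cc3ccccc3)COC2=O)cc(OCc2ccccc2)c1OCc1ccccc1
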